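**Plan** (upper unit: rings A benzo, B aryl, C pyran; lower unit: rings D benzo, E aryl, F pyran)
1. Retrosynthesis: the six benzyl ethers come off last; ring E is cut from lower C2 at an oxocarbenium ion; then lower C3–C4 and O1–C2 of ring F are cut together, giving a ring D o-quinone methide and benzyloxyacetaldehyde.
2. Enabling feature: in ring F, O1 sits on ring D carbon C8a, the neighbouring C4a carries the unsubstituted C4 methylene, and C3 is an oxygenated stereocentre. C8a(=O)/C4a(=CH2) is therefore an o-quinone methide and C2–C3 an α-oxy aldehyde.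
3. Upper unit: ring C is cut at C4–C3 and O1–C2 into a ring A o-quinone methide bearing ring D on its methide carbon and 4-benzyloxystyrene; the diaryl carbinol comes from a ring D aryllithium and a ring A salicylaldehyde.
4. Forward order: rings D and A joined, ring C closed by [4+2], ring D phenol unmasked and sulfonylmethylated, ring F closed as a lactol, ring E added at lower C2, debenzylation.
5. Stereochemistry: upper C4 and C2 (S,S, 2,4-cis) from a chiral Brønsted acid-catalysed endo cycloaddition; lower C3 (R) from the chiral amine catalyst; lower C2 (R, cis to C3–O) from addition to the oxocarbenium ion under control of C3.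

Key step: step 7

Assumption: the binaphthyl phosphoramide in step 4 is expected by analogy to give useful induction; the catalyst enantiomer is chosen to deliver the 4S flavan.

**Step 1**
Reactants: 1 3,5-bis(benzyloxy)phenol
Product: 2 [3,5-bis(benzyloxy)phenoxy]triisopropylsilane
Conditions: i-Pr3SiCl, imidazole, DMF, rt
Reagents that add atoms: triisopropylsilyl chloride, CC(C)[Si](Cl)(C(C)C)C(C)C
Why: Standard silylation of a phenol (silyl chloride/imidazole); the bulky, weakly coordinating silyl ether masks the oxygen that later becomes the free ring D phenol, is orthogonal to benzyl ethers and keeps the next lithiation away from its own ortho positions.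

**Step 2**
Reactants: 2 [3,5-bis(benzyloxy)phenoxy]triisopropylsilane (2.2 equiv); 3 4-(benzyloxy)-2-hydroxybenzaldehyde
Product: 5 [4-(benzyloxy)-2-hydroxyphenyl][2,6-bis(benzyloxy)-4-(triisopropylsilyloxy)phenyl]methanol (racemic carbinol), via ring D aryllithium 4 (not isolated)
Conditions: n-BuLi, THF, 0 °C; then 3, −78 to 0 °C; H2O quench
Reagents that add atoms: none
Why: Directed ortho-lithiation at the C–H flanked by the two benzyloxy groups (doubly activated, and n-BuLi at 0 °C should favour it over benzylic deprotonation) followed by 1,2-addition of the aryllithium to the aldehyde gives the diaryl carbinol; the first equivalent of 4 only deprotonates the phenol of 3 and reverts to 2, and the racemic carbinol centre is erased in step 4.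

**Step 3**
Reactants: 6 4-(benzyloxy)benzaldehyde
Product: 7 1-(benzyloxy)-4-ethenylbenzene (4-benzyloxystyrene)
Conditions: Ph3PCH3Br, KOtBu, THF, 0 °C to rt
Reagents that add atoms: methyltriphenylphosphonium bromide, C[P+](c1ccccc1)(c1ccccc1)c1ccccc1.[Br-]
Why: Wittig methylenation of an aromatic aldehyde with the unstabilised ylide gives the electron-rich styrene needed as dienophile.

**Step 4**
Reactants: 5 the diaryl carbinol; 7 4-benzyloxystyrene
Product: 9 (2S,4S)-7-(benzyloxy)-2-[4-(benzyloxy)phenyl]-4-[2,6-bis(benzyloxy)-4-(triisopropylsilyloxy)phenyl]chromane, via ring A o-quinone methide 8 (not isolated)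
Conditions: 3,3'-bis(2,4,6-triisopropylphenyl)-1,1'-binaphthyl-2,2'-diyl N-triflylphosphoramide (10 mol %, using the enantiomer that gives 4S), toluene, −20 °C
Reagents that add atoms: none
Why: The strong chiral Brønsted acid dehydrates 5 to o-quinone methide 8 and stays hydrogen-bonded to it, so that the inverse-electron-demand oxa-Diels–Alder reaction with the electron-rich styrene (a known reaction of o-hydroxybenzhydrols with styrenes under chiral N-triflylphosphoramide catalysis) forms upper C4–C3 and O1–C2 through an endo transition state, the catalyst pocket choosing the face of the methide carbon (C4, S) and the endo approach placing ring B cis to ring D (C2, S).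

**Step 5**
Reactants: 9 the silyl-protected flavan
Product: 10 3,5-bis(benzyloxy)-4-{(2S,4S)-7-(benzyloxy)-2-[4-(benzyloxy)phenyl]chroman-4-yl}phenol
Conditions: Bu4NF, AcOH, THF, 0 °C
Reagents that add atoms: none
Why: Fluoride-induced cleavage of the aryl silyl ether, buffered with acetic acid so that the electron-rich phenoxide is protonated at once, frees the ring D phenol and leaves the benzyl ethers and both stereocentres untouched.

**Step 6**
Reactants: 10 the ring D phenol
Product: 11 3,5-bis(benzyloxy)-4-{(2S,4S)-7-(benzyloxy)-2-[4-(benzyloxy)phenyl]chroman-4-yl}-2-[(4-methylphenyl)sulfonylmethyl]phenol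
Conditions: (CH2O)n (1 equiv), p-TolSO2Na, HCO2H, THF/H2O, rt
Reagents that add atoms: formaldehyde (from paraformaldehyde), C=O; sodium p-toluenesulfinate, Cc1ccc(cc1)S(=O)[O-].[Na+]
Why: Mannich-type three-component sulfonylmethylation, in which the phenol is hydroxymethylated ortho to OH, the benzylic alcohol ionises in formic acid and the sulfinate captures the cation as the sulfone; the two ortho positions of ring D are interchanged by rotation about the C4–aryl bond and give one constitution, the ether rings A and B are far less nucleophilic than the free phenol, and one equivalent of formaldehyde limits double substitution.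

**Step 7**
Reactants: 11 the ortho-(tosylmethyl)phenol; 12 benzyloxyacetaldehyde
Product: 14 (3R)-3,5,7-tris(benzyloxy)-6-{(2S,4S)-7-(benzyloxy)-2-[4-(benzyloxy)phenyl]chroman-4-yl}chroman-2-ol (both C2 anomers), via ring D o-quinone methide 13 (not isolated)
Conditions: (S)-2-[diphenyl(trimethylsilyloxy)methyl]pyrrolidine (20 mol %), Na2CO3, CH2Cl2, 0 °C to rt
Reagents that add atoms: none
Why: Na2CO3 deprotonates the ring D phenol of 11 and 1,4-elimination of p-toluenesulfinate releases o-quinone methide 13, while the amine and 12 condense to the E-enamine. The enamine carbon bearing the benzyloxy group adds to the exocyclic methylene of 13 (Michael addition, lower C3–C4), which rearomatises ring D to a phenoxide. This phenoxide attacks the iminium carbon in a 6-exo-trig closure (O1–C2), so that ring F arises as a cyclic N,O-acetal which water converts into lactol 14 with release of the amine. The closest known reaction is the secondary-amine-catalysed formal [4+2] annulation of sulfone-derived o-quinone methides with enolisable aldehydes to chroman-2-ols. C3 is set as R because the diphenyl(trimethylsilyloxy)methyl group of the (S)-pyrrolidine shields one face of the s-trans E-enamine, whereas the anomeric C2 forms as a mixture that is erased in step 9. The step needs this facial selectivity and trapping of 13 before it dimerises; the methylene of 13 is its only electrophilic carbon and the single phenol oxygen lies ortho to it, so only the 4→6-linked ring F can close, and slow heterogeneous release of 13 in the presence of excess 12 favours the cross reaction.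

**Step 8**
Reactants: 14 the lactol
Product: 15 (3R)-3,5,7-tris(benzyloxy)-6-{(2S,4S)-7-(benzyloxy)-2-[4-(benzyloxy)phenyl]chroman-4-yl}chroman-2-yl acetate (both C2 anomers)
Conditions: Ac2O, pyridine, DMAP (cat.), CH2Cl2, 0 °C
Reagents that add atoms: acetic anhydride, CC(=O)OC(C)=O
Why: Acylation of the hemiacetal hydroxyl under nucleophilic catalysis gives the anomeric acetate as leaving group for step 9; the closed lactol form keeps C3 from epimerising and the anomeric mixture is of no consequence.

**Step 9**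
Reactants: 15 the anomeric acetate; 16 (4-benzyloxyphenyl)magnesium bromide (commercial THF solution)
Product: 19 (2R,3R)-3,5,7-tris(benzyloxy)-2-[4-(benzyloxy)phenyl]-6-{(2S,4S)-7-(benzyloxy)-2-[4-(benzyloxy)phenyl]chroman-4-yl}chromane, via arylzinc bromide 17 (not isolated), via ring F oxocarbenium ion 18 (not isolated)
Conditions: 16, ZnBr2, THF, 0 °C; then 15, BF3·OEt2, CH2Cl2, −78 to −30 °C
Reagents that add atoms: none
Why: ZnBr2 turns the Grignard reagent into the milder arylzinc 17, BF3·OEt2 ionises the anomeric acetate to oxocarbenium ion 18, and aryl transfer to C2 (Lewis acid-mediated C-arylation of an anomeric acetate, as in C-aryl glycoside synthesis) should occur on the face that lets the C3 benzyloxy group stay pseudo-equatorial while the new bond forms pseudo-axially through a half-chair, which places ring E cis to C3–O and sets C2 as R.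

**Step 10**
Reactants: 19 the hexabenzyl ether
Product: 20 (2R,3R)-2-(4-hydroxyphenyl)-6-[(2S,4S)-7-hydroxy-2-(4-hydroxyphenyl)chroman-4-yl]chromane-3,5,7-triol (CNP0167324.1)
Conditions: H2 (1 atm), Pd(OH)2/C, THF/MeOH, rt
Reagents that add atoms: none
Why: Catalytic hydrogenolysis of the six benzyl ethers over Pd(OH)2/C under neutral conditions, under which the cyclic benzylic C2–O1 ethers of flavans persist, should release the target with all four stereocentres unchanged.

**Compound list**
1 | 3,5-bis(benzyloxy)phenol | Oc1cc(OCc2ccccc2)cc(OCc2ccccc2)c1 | starting material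
2 | [3,5-bis(benzyloxy)phenoxy]triisopropylsilane | CC(C)[Si](Oc1cc(OCc2ccccc2)cc(OCc2ccccc2)c1)(C(C)C)C(C)C | intermediate
3 | 4-(benzyloxy)-2-hydroxybenzaldehyde | O=Cc1ccc(OCc2ccccc2)cc1O | starting material
4 | [2,6-bis(benzyloxy)-4-(triisopropylsilyloxy)phenyl]lithium | [Li]c1c(OCc2ccccc2)cc(O[Si](C(C)C)(C(C)C)C(C)C)cc1OCc1ccccc1 | intermediate (not isolated)
5 | [4-(benzyloxy)-2-hydroxyphenyl][2,6-bis(benzyloxy)-4-(triisopropylsilyloxy)phenyl]methanol, racemic | OC(c1ccc(OCc2ccccc2)cc1O)c1c(OCc2ccccc2)cc(O[Si](C(C)C)(C(C)C)C(C)C)cc1OCc1ccccc1 | intermediate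
6 | 4-(benzyloxy)benzaldehyde | O=Cc1ccc(OCc2ccccc2)cc1 | starting material
7 | 1-(benzyloxy)-4-ethenylbenzene | C=Cc1ccc(OCc2ccccc2)cc1 | intermediate
8 | 3-(benzyloxy)-6-{[2,6-bis(benzyloxy)-4-(triisopropylsilyloxy)phenyl]methylidene}cyclohexa-2,4-dien-1-one (ring A o-quinone methide) | O=C1C=C(OCc2ccccc2)C=CC1=Cc1c(OCc2ccccc2)cc(O[Si](C(C)C)(C(C)C)C(C)C)cc1OCc1ccccc1 | intermediate (not isolated)
9 | (2S,4S)-7-(benzyloxy)-2-[4-(benzyloxy)phenyl]-4-[2,6-bis(benzyloxy)-4-(triisopropylsilyloxy)phenyl]chromane | c1ccccc1COc1ccc([C@@H]2C[C@H](c3c(OCc5ccccc5)cc(O[Si](C(C)C)(C(C)C)C(C)C)cc3OCc3ccccc3)c3ccc(OCc5ccccc5)cc3O2)cc1 | intermediate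
10 | 3,5-bis(benzyloxy)-4-{(2S,4S)-7-(benzyloxy)-2-[4-(benzyloxy)phenyl]chroman-4-yl}phenol | c1ccccc1COc1ccc([C@@H]2C[C@H](c3c(OCc5ccccc5)cc(O)cc3OCc3ccccc3)c3ccc(OCc5ccccc5)cc3O2)cc1 | intermediate
11 | 3,5-bis(benzyloxy)-4-{(2S,4S)-7-(benzyloxy)-2-[4-(benzyloxy)phenyl]chroman-4-yl}-2-[(4-methylphenyl)sulfonylmethyl]phenol | c1ccccc1COc1ccc([C@@H]2C[C@H](c3c(OCc5ccccc5)cc(O)c(CS(=O)(=O)c5ccc(C)cc5)c3OCc3ccccc3)c3ccc(OCc5ccccc5)cc3O2)cc1 | intermediate
12 | benzyloxyacetaldehyde | O=CCOCc1ccccc1 | starting material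
13 | 3,5-bis(benzyloxy)-4-{(2S,4S)-7-(benzyloxy)-2-[4-(benzyloxy)phenyl]chroman-4-yl}-6-methylidenecyclohexa-2,4-dien-1-one (ring D o-quinone methide) | c1ccccc1COc1ccc([C@@H]2C[C@H](C3=C(OCc5ccccc5)C(=C)C(=O)C=C3OCc3ccccc3)c3ccc(OCc5ccccc5)cc3O2)cc1 | intermediate (not isolated)
14 | (3R)-3,5,7-tris(benzyloxy)-6-{(2S,4S)-7-(benzyloxy)-2-[4-(benzyloxy)phenyl]chroman-4-yl}chroman-2-ol, C2 anomers | c1ccccc1COc1ccc([C@@H]2C[C@H](c3c(OCc5ccccc5)cc4c(c3OCc3ccccc3)C[C@@H](OCc3ccccc3)C(O)O4)c3ccc(OCc5ccccc5)cc3O2)cc1 | intermediate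
15 | (3R)-3,5,7-tris(benzyloxy)-6-{(2S,4S)-7-(benzyloxy)-2-[4-(benzyloxy)phenyl]chroman-4-yl}chroman-2-yl acetate, C2 anomers | c1ccccc1COc1ccc([C@@H]2C[C@H](c3c(OCc5ccccc5)cc4c(c3OCc3ccccc3)C[C@@H](OCc3ccccc3)C(OC(C)=O)O4)c3ccc(OCc5ccccc5)cc3O2)cc1 | intermediate
16 | (4-benzyloxyphenyl)magnesium bromide | Br[Mg]c1ccc(OCc2ccccc2)cc1 | starting material
17 | (4-benzyloxyphenyl)zinc bromide | Br[Zn]c1ccc(OCc2ccccc2)cc1 | intermediate (not isolated)
18 | (3R)-3,5,7-tris(benzyloxy)-6-{(2S,4S)-7-(benzyloxy)-2-[4-(benzyloxy)phenyl]chroman-4-yl}-3,4-dihydrochromenylium (ring F oxocarbenium ion) | c1ccccc1COc1ccc([C@@H]2C[C@H](c3c(OCc5ccccc5)cc4c(c3OCc3ccccc3)C[C@@H](OCc3ccccc3)C=[O+]4)c3ccc(OCc5ccccc5)cc3O2)cc1 | intermediate (not isolated)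
19 | (2R,3R)-3,5,7-tris(benzyloxy)-2-[4-(benzyloxy)phenyl]-6-{(2S,4S)-7-(benzyloxy)-2-[4-(benzyloxy)phenyl]chroman-4-yl}chromane | c1ccccc1COc1ccc([C@@H]2C[C@H](c3c(OCc5ccccc5)cc4c(c3OCc3ccccc3)C[C@@H](OCc3ccccc3)[C@@H](c3ccc(OCc5ccccc5)cc3)O4)c3ccc(OCc5ccccc5)cc3O2)cc1 | intermediate
20 | (2R,3R)-2-(4-hydroxyphenyl)-6-[(2S,4S)-7-hydroxy-2-(4-hydroxyphenyl)chroman-4-yl]chromane-3,5,7-triol | Oc1ccc([C@@H]2C[C@H](c3c(O)cc4c(c3O)C[C@@H](O)[C@@H](c3ccc(O)cc3)O4)c3ccc(O)cc3O2)cc1 | target

**Step count**
Total: 10 steps. Longest linear sequence: 9 steps (1, 2, 4, 5, 6, 7, 8, 9, 10); step 3 is a one-step branch.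

**Steps most likely to fail**

Step 4. The risk is weak enantiofacial discrimination: the methide carbon carries a 2,6-disubstituted aryl group and the quinone methide is so stabilised that it may react as a loose ion pair; self-alkylation of the electron-rich ring A could also compete. Fallback, setting out from 5 and 7: the cycloaddition is run with an achiral acid (diphenyl phosphate, toluene), which should still give the 2,4-cis flavan, now as the racemate of 9, racemic cis flavan F1. The enantiomers are then separated by preparative chromatography on a chiral stationary phase (cellulose tris(3,5-dimethylphenylcarbamate)), and the (2S,4S) enantiomer rejoins the route as 9.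

Step 7. The risk is that the unsubstituted quinone methide dimerises faster than the enamine adds, or that the C3 configuration erodes through enamine formation from the open-chain aldehyde form of the lactol. Fallback, setting out from 11: an excess of the sodium enolate of (S)-4-benzyl-3-(benzyloxyacetyl)oxazolidin-2-one (NaN(SiMe3)2, THF, −78 °C; one equivalent serves to release 13) adds to 13 from the face opposite the benzyl group of the auxiliary to give the (2R)-imide adduct F2. On warming, the ring D phenoxide closes onto the imide carbonyl and expels the oxazolidinone to give the (3R)-3-benzyloxychroman-2-one F3. Reduction with i-Bu2AlH in CH2Cl2 at −78 °C returns to the route at lactol 14.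

Step 9. The risk is loss of 2,3-cis selectivity in the benzo-fused oxocarbenium ion, Lewis acid-induced ionisation at upper C2 or C4, or aryl transfer that is too slow. Fallback, setting out from 14: excess 16 in THF opens the lactol and adds to the aldehyde to give the 1-aryl-propane-1-ol F4 as a mixture at the new carbinol. MnO2 in CH2Cl2 oxidises the benzylic alcohol to the aryl ketone F5. Zn(BH4)2 in Et2O reduces it under chelation by the α-benzyloxy group to the anti (1S,2R) alcohol F6. Mitsunobu etherification (PPh3, DIAD, THF) closes ring F with inversion at the benzylic carbon and returns to the route at 19.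

**Further compounds**
F1 | step 4 | racemic (2S*,4S*)-7-(benzyloxy)-2-[4-(benzyloxy)phenyl]-4-[2,6-bis(benzyloxy)-4-(triisopropylsilyloxy)phenyl]chromane (racemate of 9, one enantiomer drawn) | c1ccccc1COc1ccc([C@@H]2C[C@H](c3c(OCc5ccccc5)cc(O[Si](C(C)C)(C(C)C)C(C)C)cc3OCc3ccccc3)c3ccc(OCc5ccccc5)cc3O2)cc1
F2 | step 7 | (4S)-4-benzyl-3-[(2R)-2-(benzyloxy)-3-{2,4-bis(benzyloxy)-3-[(2S,4S)-7-(benzyloxy)-2-(4-benzyloxyphenyl)chroman-4-yl]-6-hydroxyphenyl}propanoyl]oxazolidin-2-one | c1ccccc1COc1ccc([C@@H]2C[C@H](c3c(OCc5ccccc5)cc(O)c(c3OCc3ccccc3)C[C@@H](OCc3ccccc3)C(=O)N3[C@@H](Cc5ccccc5)COC3=O)c3ccc(OCc5ccccc5)cc3O2)cc1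
F3 | step 7 | (3R)-3,5,7-tris(benzyloxy)-6-{(2S,4S)-7-(benzyloxy)-2-[4-(benzyloxy)phenyl]chroman-4-yl}chroman-2-one | c1ccccc1COc1ccc([C@@H]2C[C@H](c3c(OCc5ccccc5)cc4c(c3OCc3ccccc3)C[C@@H](OCc3ccccc3)C(=O)O4)c3ccc(OCc5ccccc5)cc3O2)cc1
F4 | step 9 | (2R)-2-(benzyloxy)-1-[4-(benzyloxy)phenyl]-3-{2,4-bis(benzyloxy)-3-[(2S,4S)-7-(benzyloxy)-2-(4-benzyloxyphenyl)chroman-4-yl]-6-hydroxyphenyl}propan-1-ol (C1 epimers) | c1ccccc1COc1ccc([C@@H]2C[C@H](c3c(OCc5ccccc5)cc(O)c(c3OCc3ccccc3)C[C@@H](OCc3ccccc3)C(O)c3ccc(OCc5ccccc5)cc3)c3ccc(OCc5ccccc5)cc3O2)cc1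
F5 | step 9 | (2R)-2-(benzyloxy)-1-[4-(benzyloxy)phenyl]-3-{2,4-bis(benzyloxy)-3-[(2S,4S)-7-(benzyloxy)-2-(4-benzyloxyphenyl)chroman-4-yl]-6-hydroxyphenyl}propan-1-one | c1ccccc1COc1ccc([C@@H]2C[C@H](c3c(OCc5ccccc5)cc(O)c(c3OCc3ccccc3)C[C@@H](OCc3ccccc3)C(=O)c3ccc(OCc5ccccc5)cc3)c3ccc(OCc5ccccc5)cc3O2)cc1
F6 | step 9 | (1S,2R)-2-(benzyloxy)-1-[4-(benzyloxy)phenyl]-3-{2,4-bis(benzyloxy)-3-[(2S,4S)-7-(benzyloxy)-2-(4-benzyloxyphenyl)chroman-4-yl]-6-hydroxyphenyl}propan-1-ol | c1ccccc1COc1ccc([C@@H]2C[C@H](c3c(OCc5ccccc5)cc(O)c(c3OCc3ccccc3)C[C@@H](OCc3ccccc3)[C@@H](O)c3ccc(OCc5ccccc5)cc3)c3ccc(OCc5ccccc5)cc3O2)cc1
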